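**Remark on the chemistry (assumption):** the olefination in step 1 is expected to give an E/Z mixture. Compounds 3, 4, 5 and 8 are drawn as the E-derived isomers and the mixture is carried forward, because the alkene geometry is erased when C2 becomes tetrahedral in step 4.

## Analysis of the target

Euglobal G3 (12) is a chroman whose C2 is a spiro atom shared with C2' of a pinane (6,6-dimethylbicyclo[3.1.1]heptane) unit. Its benzene ring is fully substituted: O1 at C8a, hydroxyls at C5 and C7, a formyl group at C8 and an isovaleryl group at C6. There are three stereocentres. The bridgeheads C1' (R) and C5' (S) are locked to each other by the bicycle and come from the chiral pool. At the spiro carbon C2 (R), O1 lies on the face turned away from the gem-dimethyl bridge C6' and toward the methylene bridge C7', so C3 sits under the gem-dimethyl bridge. The sensitive points are the tertiary alkyl aryl ether next to the cyclobutane (ionisation of C2–O1 would give a cation that rearranges or opens the four-membered ring), the aryl aldehyde, and the acidic chelated phenols. The second difficulty is regiochemical: C6 and C8 are both flanked by two oxygens, and exchanging formyl and isovaleryl gives an isomeric skeleton, so the two carbonyl groups must be placed by design. The plan rests on one feature: the pyran ring ties arene carbon C4a to phenol oxygen O1 through the three-carbon unit C4–C3–C2, whose far end is the quaternary pinane carbon. That unit is the chain of a β,β-disubstituted enal (C4 the aldehyde carbon, C2 the β-carbon) laid against one C–H/O–H edge of a phenol.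

## Retrosynthetic reasoning

**12 ⇒ 11.** The C6–C(acyl) bond is cut first. In 11, C6 is the only unsubstituted ring carbon; it lies between the 5- and 7-hydroxyls, para to O1 and meta to the formyl group, so an electrophilic acylation has nowhere else to go. Keeping the ketone out until the end leaves the earlier arene with a single chelating carbonyl, which is what makes one hydroxyl distinguishable for protection and keeps the ring nucleophilic for the ring-forming step. The forward reaction must C-acylate without ionising the spiro ether.

**11 ⇒ 9.** Two functional-group changes are undone together: the C3=C4 double bond and the 5-O-benzyl group. The chromene is what the key reaction delivers, and the benzyl ether is its regiochemical control element; one hydrogenation should remove both. The forward step must spare the aldehyde and the cyclobutane.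

**9 ⇒ 7 + 5.** The bonds C4–C4a and O1–C2 are cut. These are the two bonds that join arene and terpene, and cutting them gives a symmetrical phenol 7 and the enal 5, whose three carbons map onto C4, C3 and C2. Other cuts through the pyran ring would leave the quaternary C–O centre to be made by an ionic addition to a pinene-type alkene, with cationic character next to the cyclobutane. The gain is one ring, two skeletal bonds and the spiro stereocentre in a single step. The forward reaction must bond carbon (not oxygen) of 7 to the aldehyde carbon of 5 and then close through the correct oxygen on the correct face.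

**5 ⇒ 3 ⇒ 1 + 2.** The exocyclic C=C bond is cut, which is a two-carbon homologation of (+)-nopinone 1 with phosphonate 2. A nitrile is chosen as the carbonyl surrogate because one partial reduction then gives the aldehyde. Both bridgehead stereocentres are bought with 1 and cannot epimerise, since the bridgehead cannot enolise.

**7 ⇒ 6.** The O–CH2Ph bond is cut. In 6 the 4-hydroxyl is the only one not chelated to the formyl oxygen, so it can be alkylated selectively. Blocking it leaves, next to each free ring carbon, only the hydroxyl adjacent to the formyl group.

## Alternatives that were turned down

**Alternative 1:** aryne–nitrile oxide cycloaddition for the C6 acyl group.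
- Disconnection: the C6 ketone and the C7 oxygen are taken back together to an isoxazole, so C6–C(acyl) and C7–O are cut and the arene becomes a C6≡C7 aryne.
- Forward key step: a fluoride source would release the aryne from ortho-silyl aryl triflate A2 and the 1,3-dipole from chlorooxime A3. Their [3+2] cycloaddition would give the fused isoxazole A1; N–O cleavage and ketimine hydrolysis would later unveil the 6-isovaleryl-7-hydroxy pair.
- For: the acyl carbon enters under neutral conditions at room temperature. The C5 acetal oxygen polarises the aryne so that the oxygen terminus of the dipole goes to C7 and the carbon terminus to C6. On this point it is stronger than the chosen route, whose last step is a Friedel–Crafts acylation.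
- Against: A2 already contains the whole spirochroman, so this plan does not say how the ring and spiro centre are made and needs a second ring-forming strategy in front of it. A2 also needs a regioselective silylation between two oxygens and a triflation on a crowded arene. Aliphatic nitrile oxides dimerise readily. After A1 there remain N–O cleavage, imine hydrolysis, formylation at C8 and acidic acetal removal, so an electrophilic substitution and an acid step on the sensitive ether are still required.
- Comparison: it exchanges one risky acylation for five or six extra operations. The chosen strategy instead sets the pyran ring, the spiro stereocentre and the full substitution pattern from two simple partners, and keeps a neutral photochemical fallback for the acylation.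

**Alternative 2:** pyranone-to-acylphloroglucinol ring transformation.
- Disconnection: the benzene ring itself, at C5–C6. The arene is traced back to the fused 2-pyranone A5, whose lactone carbonyl becomes C5 and whose 2-oxoalkyl side chain carries C6 and the isovaleryl group.
- Forward key step: a magnesium alkoxide base would open the lactone to a triketo ester. The central carbon of the 1,3-diketone would then acylate the ester (Claisen condensation), closing the carbocycle, which aromatises to 8-deformyl euglobal G3 A4.
- For: the isovaleryl group arrives with the chain and its position between two hydroxyls is fixed by construction. The conditions are basic and harmless to the tertiary ether. Only a formylation at C8 remains, and formylating an acylphloroglucinol is the easier direction of electrophilic substitution compared with acylating a formylphloroglucinol. On this point the alternative is stronger.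
- Against: A5 is not simple. The spiro-dihydropyran must first be annulated onto a hydroxypyranone, which is the same ring-forming problem moved to a less convenient substrate. Its C3=C4 bond must be reduced beside the pyranone, and the side chain must be built by acylation at the γ-methyl position. The opened triketo ester can also close by aldol condensation, and alkoxide can cleave the β-diketone.
- Comparison: the step count is roughly double. The chosen strategy starts from an arene that already carries the oxygens and the formyl group, and answers the one regiochemical question with a single benzyl group.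

**Alternative 3:** phenol oxa-Michael closure onto a bicyclic enone.
- Disconnection: O1–C2 only. The terpene is carried at the enone oxidation level: A7 bears the 2-arylethyl chain on the β-carbon of a verbenone-type enone.
- Forward key step: the C8a phenoxide would add in conjugate fashion (6-endo) to the enone β-carbon to give spiro ketone A6.
- For: the C3–C4 linkage would come from simple alkylation chemistry. The closure is basic and cation-free. The gem-dimethyl bridge steers the oxygen to the same face, so stereocontrol is as good as in the chosen route.
- Against: the addition makes a tertiary ether at a β,β-disubstituted enone and is reversible, so A6 can eliminate again in any later basic step. The C4' carbonyl is absent from the target and needs a deoxygenation sequence; its basic variants invite the retro-Michael reaction and its thioacetal variants need Lewis acid. After acetal removal the arene has two free positions, C6 and C8, each flanked by two oxygens, so formyl and isovaleryl would be placed by two substitutions with no built-in control.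
- Comparison: equal on stereocontrol, but weaker on regiocontrol and on step count. The chosen strategy forms C4–C4a and O1–C2 together and carries the formyl group through as the regiochemical marker.

Key step: step 4

## Route

**Step 1**
Reactants: 1 (+)-nopinone [(1R,5S)-6,6-dimethylbicyclo[3.1.1]heptan-2-one]; 2 diethyl (cyanomethyl)phosphonate
Product: 3 (E)-2-[(1R,5S)-6,6-dimethylbicyclo[3.1.1]heptan-2-ylidene]acetonitrile
Conditions: NaH, THF, 0 → 50 °C
Reagents that add atoms: none
Why: Horner–Wadsworth–Emmons olefination; the small stabilised cyanomethylphosphonate anion should add to the hindered ketone, and the bridgehead C1 cannot enolise, so both stereocentres stay intact. The E/Z outcome does not matter downstream.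

**Step 2**
Reactants: 3 (E)-2-[(1R,5S)-6,6-dimethylbicyclo[3.1.1]heptan-2-ylidene]acetonitrile
Product: 5 (E)-2-[(1R,5S)-6,6-dimethylbicyclo[3.1.1]heptan-2-ylidene]acetaldehyde, via N-diisobutylalumino aldimine 4 (not isolated)
Conditions: i-Bu2AlH (1.2 equiv), toluene, −78 °C; MeOH, then aq. KNaC4H4O6 (potassium sodium tartrate), rt
Reagents that add atoms: water, O
Why: Partial reduction of a conjugated nitrile: one hydride adds to give the N-alumino aldimine, which is stable at low temperature and hydrolyses on work-up to the enal without reduction of the C=C bond. The buffered, non-acidic work-up avoids protonating the enal next to the cyclobutane.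

**Step 3**
Reactants: 6 2,4,6-trihydroxybenzaldehyde
Product: 7 4-(benzyloxy)-2,6-dihydroxybenzaldehyde
Conditions: BnBr (1.0 equiv), NaHCO3 (1.1 equiv), DMF, 25 → 40 °C
Reagents that add atoms: benzyl bromide, BrCc1ccccc1
Why: Williamson ether synthesis; the 4-hydroxyl is the only one not hydrogen-bonded to the formyl oxygen and is the most acidic (vinylogous acid), so one equivalent of weak base should ionise and alkylate it selectively.

**Step 4**
Reactants: 7 4-(benzyloxy)-2,6-dihydroxybenzaldehyde; 5 (E)-2-[(1R,5S)-6,6-dimethylbicyclo[3.1.1]heptan-2-ylidene]acetaldehyde
Product: 9 (2R,1'R,5'S)-5-(benzyloxy)-7-hydroxy-6',6'-dimethylspiro[2H-chromene-2,2'-bicyclo[3.1.1]heptane]-8-carbaldehyde (O1 anti to the gem-dimethyl bridge), via oxatriene dienone 8 (not isolated)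
Conditions: ethylenediammonium diacetate (20 mol%), toluene, 110 °C, azeotropic removal of water
Reagents that add atoms: none
Why: The ammonium acetate converts 5 into an iminium ion, and C3 of 7 (ortho to the free 2-hydroxyl, para to the 6-hydroxyl) adds to the iminium carbon in a Knoevenagel/Mannich-type 1,2-addition, conjugate addition being blocked because the β-carbon is fully substituted. Loss of the amine gives the 1-oxatriene 8, a vinylogous ortho-quinone methide, which closes by thermal disrotatory oxa-6π electrocyclisation, forming O1–C2 and the pyran ring with rearomatisation as the driving force. The closest known reaction type is the formal [3+3] annulation of resorcinol-type phenols and 1,3-dicarbonyl compounds with β,β-disubstituted enals to 2H-chromenes. The ring is closed in the 6π electrocyclic mode and not by an ionic addition, so no positive charge develops at the pinane carbon and the cyclobutane should not be at risk. The spiro stereocentre is set in the electrocyclisation: the syn-methyl of the C6' bridge covers one face of the exocyclic alkene terminus, so the oxygen should bond from the face of the C7' methylene bridge, which places C3 under the gem-dimethyl bridge and gives the 2R configuration. Each geometrical isomer of the triene can close through either helical conformer, and in both the bicycle selects the helix, so the E/Z composition of 5 should not matter. Regioselectivity is secured by the substrate: C3 and C5 of 7 are equivalent by symmetry, and the only free hydroxyl ortho to the new side chain is the one next to the formyl group, the other neighbour being the benzyl ether, so only the 8-formyl chromene can form. Reversible imine formation between the catalyst and the aryl aldehyde is non-productive and should be undone on aqueous work-up.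

**Step 5**
Reactants: 9 (2R,1'R,5'S)-5-(benzyloxy)-7-hydroxy-6',6'-dimethylspiro[2H-chromene-2,2'-bicyclo[3.1.1]heptane]-8-carbaldehyde
Product: 11 (2R,1'R,5'S)-5,7-dihydroxy-6',6'-dimethylspiro[chromane-2,2'-bicyclo[3.1.1]heptane]-8-carbaldehyde, via benzyl ether chroman 10 (not isolated)
Conditions: H2 (1 atm), 10% Pd/C, EtOAc, rt, stopped after uptake of 2 equiv H2
Reagents that add atoms: none
Why: Heterogeneous catalytic hydrogenation should saturate the cis-disubstituted styrenyl C3=C4 bond and then hydrogenolyse the benzyl ether. No stereocentre is formed, and the chelated, electron-rich salicylaldehyde carbonyl is a vinylogous acid that should resist reduction under neutral, low-pressure conditions.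

**Step 6**
Reactants: 11 (2R,1'R,5'S)-5,7-dihydroxy-6',6'-dimethylspiro[chromane-2,2'-bicyclo[3.1.1]heptane]-8-carbaldehyde
Product: 12 euglobal G3, (2R,1'R,5'S)-5,7-dihydroxy-6',6'-dimethyl-6-(3-methylbutanoyl)spiro[chromane-2,2'-bicyclo[3.1.1]heptane]-8-carbaldehyde
Conditions: Me2CHCH2COCl (1.5 equiv), TiCl4 (3 equiv), CH2Cl2, −20 → 0 °C; cold aq. KNaC4H4O6
Reagents that add atoms: 3-methylbutanoyl chloride, CC(C)CC(=O)Cl
Why: Friedel–Crafts acylation at C6, the only unsubstituted ring carbon, which is activated by two ortho hydroxyls and the para ether oxygen and is meta to the formyl group. The titanium phenoxides formed at O5 and O7 should deliver the acyl chloride to the ortho carbon, which allows a low temperature at which the tertiary spiro ether should not ionise.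

## Compound list

1 | (+)-nopinone, (1R,5S)-6,6-dimethylbicyclo[3.1.1]heptan-2-one | O=C1CC[C@H]2C[C@@H]1C2(C)C | starting material
2 | diethyl (cyanomethyl)phosphonate | N#CCP(=O)(OCC)OCC | starting material
3 | (E)-2-[(1R,5S)-6,6-dimethylbicyclo[3.1.1]heptan-2-ylidene]acetonitrile | N#C/C=C1\CC[C@H]2C[C@@H]1C2(C)C | intermediate
4 | N-(diisobutylalumino) aldimine of 5 | CC(C)C[Al](CC(C)C)N=C/C=C1\CC[C@H]2C[C@@H]1C2(C)C | intermediate (not isolated)
5 | (E)-2-[(1R,5S)-6,6-dimethylbicyclo[3.1.1]heptan-2-ylidene]acetaldehyde | O=C/C=C1\CC[C@H]2C[C@@H]1C2(C)C | intermediate
6 | 2,4,6-trihydroxybenzaldehyde | O=Cc1c(O)cc(O)cc1O | starting material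
7 | 4-(benzyloxy)-2,6-dihydroxybenzaldehyde | O=Cc1c(O)cc(OCc2ccccc2)cc1O | intermediate
8 | 4-(benzyloxy)-5-{2-[(1R,5S)-6,6-dimethylbicyclo[3.1.1]heptan-2-ylidene]ethylidene}-2-hydroxy-6-oxocyclohexa-1,3-diene-1-carbaldehyde (oxatriene dienone) | O=C1C(C=O)=C(O)C=C(OCc2ccccc2)\C1=C\C=C3/CC[C@H]4C[C@@H]3C4(C)C | intermediate (not isolated)
9 | (2R,1'R,5'S)-5-(benzyloxy)-7-hydroxy-6',6'-dimethylspiro[2H-chromene-2,2'-bicyclo[3.1.1]heptane]-8-carbaldehyde | O=Cc1c(O)cc(OCc2ccccc2)c2C=C[C@@]3(CC[C@H]4C[C@@H]3C4(C)C)Oc12 | intermediate
10 | (2R,1'R,5'S)-5-(benzyloxy)-7-hydroxy-6',6'-dimethylspiro[chromane-2,2'-bicyclo[3.1.1]heptane]-8-carbaldehyde | O=Cc1c(O)cc(OCc2ccccc2)c2CC[C@@]3(CC[C@H]4C[C@@H]3C4(C)C)Oc12 | intermediate (not isolated)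
11 | (2R,1'R,5'S)-5,7-dihydroxy-6',6'-dimethylspiro[chromane-2,2'-bicyclo[3.1.1]heptane]-8-carbaldehyde | O=Cc1c(O)cc(O)c2CC[C@@]3(CC[C@H]4C[C@@H]3C4(C)C)Oc12 | intermediate
12 | euglobal G3, (2R,1'R,5'S)-5,7-dihydroxy-6',6'-dimethyl-6-(3-methylbutanoyl)spiro[chromane-2,2'-bicyclo[3.1.1]heptane]-8-carbaldehyde | CC(C)CC(=O)c1c(O)c(C=O)c2c(c1O)CC[C@@]1(CC[C@H]3C[C@@H]1C3(C)C)O2 | target

## Step count and uncertain steps

Total step count: 6. Longest linear sequence: 5 steps (steps 1, 2, 4, 5 and 6, from 1); the arene branch (steps 3, 4, 5, 6) has 4.

**Step 4 (key step).**
- What may go wrong: C–C bond formation may be slow because the formyl group and the ether make the ring less nucleophilic than the free triol, so that self-condensation of 5 through its dienamine takes over. Reversible ring opening of the chromene at the reaction temperature may erode the facial selectivity at C2. The diamine catalyst may be tied up as a Schiff base of the salicylaldehyde.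
- Fallback: the same pyran ring is assembled from the other side by an inverse-demand hetero-Diels–Alder reaction of an ortho-quinone methide, which forms C3–C4 and O1–C2 instead. It sets out from 7. Mannich aminomethylation at C3 with morpholine and formaldehyde should give 4-(benzyloxy)-2,6-dihydroxy-3-(morpholin-4-ylmethyl)benzaldehyde F2. Heating F2 with (−)-β-pinene F3 (xylene, 140 °C) should expel morpholine, and the quinone methide so formed should add to the exocyclic alkene. The methylene terminus of F3 should bond to the quinone-methide carbon and the oxygen to the tertiary carbon, from the face anti to the gem-dimethyl bridge. Only the hydroxyl next to the formyl group can take part, so the regiochemistry is the same. The adduct is 10, where the route is rejoined; the hydrogenolysis of step 5 then gives 11.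

**Step 6.**
- What may go wrong: Lewis-acid or HCl-induced ionisation of the C2–O1 bond with skeletal rearrangement or opening of the cyclobutane; sluggish C-acylation because the formyl group deactivates the ring; acylation stopping at oxygen.
- Fallback: the acyl group is moved from oxygen to carbon without acid. It sets out from 11. Esterification of the non-chelated 5-hydroxyl (Me2CHCH2COCl, Et3N, CH2Cl2, 0 °C) should give (2R,1'R,5'S)-8-formyl-7-hydroxy-6',6'-dimethylspiro[chromane-2,2'-bicyclo[3.1.1]heptan]-5-yl 3-methylbutanoate F4. Irradiation of F4 (254 nm, degassed MeCN, quartz) should bring about a photo-Fries rearrangement through a caged acyl/phenoxyl radical pair. C6 is the only open ortho position and the para position is blocked, so the acyl group can only arrive at C6, and the route is rejoined at 12. An ester formed at O7 instead would migrate to the same carbon.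

**Step 5.**
- What may go wrong: over-reduction of the aryl aldehyde to the benzylic alcohol and further hydrogenolysis to a methyl group once the benzyl ether has gone, since both are benzylic C–O cleavages on palladium.
- Fallback: the two events are separated and each is given a reagent that cannot touch the aldehyde. It sets out from 9. Homogeneous hydrogenation with RhCl(PPh3)3 (H2, toluene/EtOH, rt) should saturate only the C3=C4 bond and give 10, now isolated. Transfer hydrogenolysis (Pd/C, 1,4-cyclohexadiene, EtOH, rt), in which hydrogen is supplied only as fast as the donor delivers it, should then remove the benzyl group and rejoin the route at 11. No compound outside the list arises (F0).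

**Step 3.**
- What may go wrong: over-alkylation to di-ethers and C-benzylation of the phloroglucinol nucleus, because the mono-ether is still an acidic, nucleophilic phenol.
- Fallback: over-alkylation is accepted and corrected by chelation. It sets out from 6. Benzylation with 2.2 equiv BnBr and K2CO3 in DMF should give 2,4-bis(benzyloxy)-6-hydroxybenzaldehyde F1, the last hydroxyl being held back by its hydrogen bond to the formyl group. MgBr2·OEt2 (toluene/Et2O, reflux) should then cleave only the ortho benzyl ether, which is chelated to the carbonyl, and rejoin the route at 7.

## Further compounds

F1 | step 3 | 2,4-bis(benzyloxy)-6-hydroxybenzaldehyde | O=Cc1c(O)cc(OCc2ccccc2)cc1OCc1ccccc1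
F2 | step 4 | 4-(benzyloxy)-2,6-dihydroxy-3-(morpholin-4-ylmethyl)benzaldehyde | O=Cc1c(O)cc(OCc2ccccc2)c(CN2CCOCC2)c1O
F3 | step 4 | (−)-β-pinene, (1S,5S)-6,6-dimethyl-2-methylidenebicyclo[3.1.1]heptane | C=C1CC[C@H]2C[C@@H]1C2(C)C
F0 | step 5 | none | none
F4 | step 6 | (2R,1'R,5'S)-8-formyl-7-hydroxy-6',6'-dimethylspiro[chromane-2,2'-bicyclo[3.1.1]heptan]-5-yl 3-methylbutanoate | CC(C)CC(=O)Oc1cc(O)c(C=O)c2c1CC[C@@]1(CC[C@H]3C[C@@H]1C3(C)C)O2
A1 | alternative 1 | C6–C7-fused 3-isobutylisoxazole of 5-(methoxymethoxy)spiro[chroman-2,2'-pinane] | CC(C)Cc1noc2cc3c(c(OCOC)c12)CC[C@@]1(CC[C@H]2C[C@@H]1C2(C)C)O3
A2 | alternative 1 | 5-(methoxymethoxy)-6-(trimethylsilyl)spiro[chroman-2,2'-pinan]-7-yl trifluoromethanesulfonate | COCOc1c([Si](C)(C)C)c(OS(=O)(=O)C(F)(F)F)cc2c1CC[C@@]1(CC[C@H]3C[C@@H]1C3(C)C)O2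
A3 | alternative 1 | N-hydroxy-3-methylbutanimidoyl chloride | CC(C)CC(Cl)=NO
A4 | alternative 2 | 8-deformyl euglobal G3, 6-isovaleryl-5,7-dihydroxyspiro[chroman-2,2'-pinane] | CC(C)CC(=O)c1c(O)cc2c(c1O)CC[C@@]1(CC[C@H]3C[C@@H]1C3(C)C)O2
A5 | alternative 2 | 7-(4-methyl-2-oxopentyl)-3,4-dihydrospiro[pyrano[4,3-b]pyran-2,2'-pinan]-5-one | CC(C)CC(=O)CC1=CC2=C(CC[C@@]3(CC[C@H]4C[C@@H]3C4(C)C)O2)C(=O)O1
A6 | alternative 3 | 5,7-bis(methoxymethoxy)spiro[chroman-2,2'-pinan]-4'-one | COCOc1cc2c(c(OCOC)c1)CC[C@@]1(CC(=O)[C@H]3C[C@@H]1C3(C)C)O2
A7 | alternative 3 | 4-{2-[2-hydroxy-4,6-bis(methoxymethoxy)phenyl]ethyl}-6,6-dimethylbicyclo[3.1.1]hept-3-en-2-one | COCOc1cc(O)c(CCC2=CC(=O)[C@H]3C[C@@H]2C3(C)C)c(OCOC)c1
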